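Retrosynthesis: the C1 ester and C8 acetate C–O bonds are cut first. The lactone O–C13 bond is then cut by moving the ring oxygen from C13 to the CMe2 carbon of the isobutenyl group. This is possible because O–C13 is allylic to C1′=C2′Me2, so C13 and C2′ are the two ends of one 1,1-dimethylallyl unit, and the five-membered lactone (O, C12, C11, C14, C13) has a seven-membered oxepinone isomer (O, C12, C11, C14, C13=C1′, C2′).
The oxepinone is cut at its ring alkene C13=C1′ (metathesis) and at the tertiary ester O–C12. C11–C12 goes back to a vinyl iodide and CO, C11–C14 to a terminal alkyne and acrolein, and C8–C9 to a nerol-derived C1–C8 enal and a propargyl unit.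
Forward: the chain grows linearly (C1–C8 from nerol, then C9–C11, then C14 with its vinyl group, then C12 and the 1,1-dimethylallyl ester). The seven-membered lactone is closed first and then contracted to the five-membered lactone by zerovalent palladium. The C8 acetate and the C1 ester are introduced only after the palladium step.
Stereochemistry: 2Z comes from nerol, 6E from SeO2 oxidation of the E-methyl group, C8 (S) and C14 from two catalyst-controlled additions, 10E from a syn-hydrostannation, and C13 (R) from the ring contraction, trans to the C14 oxygen.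

Key step: step 11

Locants follow the target: C1 = OCH2, C8 = acetoxy carbon, C10=C11 = exocyclic alkene, C12 = lactone carbonyl, C13 = ring O–CH, C14 = CHOH, C1′/C2′ = CH= and CMe2 of the isobutenyl group. C14 keeps one spatial arrangement throughout; its descriptor is R up to 18 and S from 19 on only because the CIP priorities change.
Assumption: the catalyst antipodes named in steps 3 and 5 are those expected to give 8S and 14R; both antipodes of each are available, so the other one would be used if the facial sense proved to be the reverse.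

Step 1
Reactants: 1 nerol
Product: 2 neryl tert-butyldiphenylsilyl ether
Conditions: TBDPSCl, imidazole, CH2Cl2, 0 °C to rt
Reagents that add atoms: tert-butyl(chloro)diphenylsilane, CC(C)(C)[Si](Cl)(c1ccccc1)c1ccccc1
Why: Imidazole-promoted silylation of the primary allylic alcohol masks C1 as an ether that zerovalent palladium cannot ionise and that should outlast the mild acid used later to free C8.

Step 2
Reactants: 2 neryl tert-butyldiphenylsilyl ether
Product: 4 (2E,6Z)-8-silyloxy-2,6-dimethylocta-2,6-dienal, via allylic alcohol 3 (not isolated)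
Conditions: SeO2 (0.2 equiv), t-BuOOH, salicylic acid (cat.), CH2Cl2, rt; then MnO2, CH2Cl2, rt
Reagents that add atoms: tert-butyl hydroperoxide, CC(C)(C)OO
Why: The SeO2/t-BuOOH allylic oxidation (ene reaction, then [2,3]-sigmatropic shift) should attack the E-methyl group of the more electron-rich distal alkene, and MnO2 oxidation should converge the alcohol/aldehyde mixture on the (E)-enal, which fixes the 6E geometry.

Step 3
Reactants: 4 (2E,6Z)-8-silyloxy-2,6-dimethylocta-2,6-dienal; 5 allenylboronic acid pinacol ester
Product: 7 (8S)-homopropargylic alcohol, via borate ester 6 (not isolated)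
Conditions: (S)-3,3′-bis(2,4,6-triisopropylphenyl)-1,1′-binaphthyl-2,2′-diyl hydrogen phosphate (10 mol%), 4 Å molecular sieves, toluene, −20 °C; aqueous NaHCO3 work-up
Reagents that add atoms: none
Why: Chiral-phosphoric-acid-catalysed propargylboration (SE2′ addition through a closed six-membered transition state in which the acid holds the boronate oxygen and the formyl hydrogen) should deliver the propargyl group to one face of the enal and set C8 as S under catalyst control.

Step 4
Reactants: 7 (8S)-homopropargylic alcohol
Product: 8 (8S)-triethylsilyl ether alkyne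
Conditions: TESCl, imidazole, DMAP (cat.), CH2Cl2, 0 °C
Reagents that add atoms: chlorotriethylsilane, CC[Si](Cl)(CC)CC
Why: Standard silyl ether formation; the triethylsilyl group is the most acid-labile of the three silyl groups carried, so C8 can be unmasked alone in step 12, and no allylic ester has to pass through the palladium steps.

Step 5
Reactants: 8 (8S)-triethylsilyl ether alkyne; 9 acrolein
Product: 10 (8S,14R)-enynol
Conditions: Me2Zn (3 equiv), (S,S)-2,6-bis{[2-(hydroxydiphenylmethyl)pyrrolidin-1-yl]methyl}-4-methylphenol (20 mol%), Ph3PO (40 mol%), toluene, 0 °C, slow addition of 9; aqueous NH4Cl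
Reagents that add atoms: none
Why: Dinuclear-zinc-catalysed enantioselective alkynylation of an α,β-unsaturated aldehyde should form the C11–C14 bond and set C14 under catalyst control, the remote C8 centre having little influence.

Step 6
Reactants: 10 (8S,14R)-enynol
Product: 12 (10E)-11-iodo alcohol, via vinylstannane 11 (not isolated)
Conditions: Bu3SnH, PdCl2(PPh3)2 (3 mol%), THF, 0 °C; then I2, CH2Cl2, 0 °C; aqueous Na2S2O3
Reagents that add atoms: tributyltin hydride, CCCC[SnH](CCCC)CCCC (its tin is held only by 11); iodine, II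
Why: Palladium-catalysed syn-hydrostannation of a propargylic alcohol should place tin on the carbon next to the carbinol (C11) and hydrogen on C10 cis to it, and iododestannylation with retention then gives the iodide in which C9 and C14 are cis, as the 10E alkylidene of the target requires.

Step 7
Reactants: 12 (10E)-11-iodo alcohol
Product: 13 C14 tert-butyldimethylsilyl ether of the iodide
Conditions: TBSOTf, 2,6-lutidine, CH2Cl2, −78 to 0 °C
Reagents that add atoms: tert-butyldimethylsilyl trifluoromethanesulfonate, CC(C)(C)[Si](C)(C)OS(=O)(=O)C(F)(F)F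
Why: Silyl triflate silylation of the hindered secondary alcohol; a protected C14 oxygen cannot close a β-lactone during the carbonylation and later serves as the bulky group that directs the C13 configuration.

Step 8
Reactants: 13 C14 tert-butyldimethylsilyl ether of the iodide
Product: 14 (10E)-carboxylic acid
Conditions: PdCl2(PPh3)2 (5 mol%), CO (1 atm), Et3N, DMF/H2O, 60 °C; then aqueous citric acid
Reagents that add atoms: carbon monoxide, [C-]#[O+]; water, O
Why: Palladium-catalysed hydroxycarbonylation of an alkenyl iodide (oxidative addition, CO insertion, hydrolysis of the acylpalladium) should install C12 with retention of the alkene geometry.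

Step 9
Reactants: 14 (10E)-carboxylic acid; 15 2-methylbut-3-en-2-ol
Product: 17 1,1-dimethylallyl ester, via acid chloride 16 (not isolated)
Conditions: 1-chloro-N,N,2-trimethylprop-1-en-1-amine, CH2Cl2, 0 °C to rt; then LiOC(CH3)2CH=CH2 (from 15 and n-BuLi), THF, −78 to 0 °C
Reagents that add atoms: 1-chloro-N,N,2-trimethylprop-1-en-1-amine, CC(C)=C(Cl)N(C)C (its chlorine is held only by 16)
Why: Acid chloride formation under neutral conditions followed by acylation of a lithium tertiary alkoxide is the standard way to a hindered tertiary ester and avoids both acid (silyl ethers) and the slow direct coupling of a tertiary alcohol.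

Step 10
Reactants: 17 1,1-dimethylallyl ester
Product: 18 seven-membered lactone
Conditions: second-generation Hoveyda–Grubbs catalyst (10 mol%), toluene (2 mM), 80 °C, argon sparge
Reagents that add atoms: none
Why: Ring-closing metathesis of the two monosubstituted alkenes should close the oxepinone with the ring-enforced cis C13=C1′ alkene, helped by the gem-dimethyl group and the sp2 atoms C11 and C12, while the trisubstituted alkenes react far more slowly with the ruthenium carbene.

Step 11
Reactants: 18 seven-membered lactone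
Product: 19 γ-lactone with three silyl ethers
Conditions: Pd(PPh3)4 (10 mol%), THF, rt to 50 °C
Reagents that add atoms: none
Why: Proposed new method: zerovalent palladium should add to the ring alkene anti to the tertiary allylic C–O bond and ionise it to a zwitterionic η3-allylpalladium carboxylate spanning C13–C1′–C2′, from which the tethered carboxylate returns at the secondary terminus C13; the closest known reaction types are the palladium-catalysed 1,3-transposition of allylic carboxylates by ionisation–recombination and the Tsuji–Trost lactonisation of carboxylates onto π-allyl complexes, neither of which has been used to contract a seven-membered allylic lactone. The five-membered ring closes by 5-exo attack of the carboxylate oxygen on the allyl terminus, anti to palladium, which leaves C1′=C2′ outside the ring as the isobutenyl alkene. C13 is set under thermodynamic control: the two identical methyl groups on C2′ allow η3–η1–η3 face exchange and the product, itself an allylic ester, can ionise again, so both C13 epimers interconvert and the lactone with the isobutenyl group trans to the bulky C14 silyloxy group should accumulate. The step needs attack at C13 instead of C2′, which the greater stability of a five-membered secondary lactone over a seven-membered tertiary one provides, and it needs ionisation at the ring ester only, which is secured because C1, C8 and C14 carry silyl ethers and no other allylic ester is present.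

Step 12
Reactants: 19 γ-lactone with three silyl ethers
Product: 20 C8 alcohol
Conditions: PPTS (cat.), MeOH/CH2Cl2, 0 °C
Reagents that add atoms: none
Why: Acid-catalysed methanolysis (selective desilylation) should cleave the triethylsilyl ether much faster than the secondary tert-butyldimethylsilyl and the primary tert-butyldiphenylsilyl ethers.

Step 13
Reactants: 20 C8 alcohol
Product: 21 C8 acetate
Conditions: Ac2O, pyridine, DMAP (cat.), CH2Cl2, 0 °C to rt
Reagents that add atoms: acetic anhydride, CC(=O)OC(C)=O
Why: DMAP-catalysed acetylation of the only free hydroxyl installs the allylic C8 acetate with retention at C8 and after the last palladium step.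

Step 14
Reactants: 21 C8 acetate
Product: 22 C1,C14-diol
Conditions: HF·pyridine, pyridine, THF, 0 °C to rt
Reagents that add atoms: none
Why: Fluoride-mediated desilylation under buffered, non-basic conditions should remove both remaining silyl ethers without touching the acetate, the lactone or the alkylidene geometry.

Step 15
Reactants: 22 C1,C14-diol; 23 (E)-3-methylpent-2-enoic acid
Product: 25 CNP0168501.1, via O-acylisourea 24 (not isolated)
Conditions: DIC (1.1 equiv), DMAP (0.1 equiv), CH2Cl2, 0 °C
Reagents that add atoms: N,N′-diisopropylcarbodiimide, CC(C)N=C=NC(C)C (its atoms are held only by 24)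
Why: Steglich esterification through the O-acylisourea should acylate the unhindered primary allylic C1 hydroxyl much faster than the secondary C14 hydroxyl flanked by the ring substituents, under conditions mild enough to keep the acid E-configured and conjugated.

Compound list
1 | nerol, (2Z)-3,7-dimethylocta-2,6-dien-1-ol | CC(C)=CCC/C(C)=C\CO | starting material
2 | tert-butyl{[(2Z)-3,7-dimethylocta-2,6-dien-1-yl]oxy}diphenylsilane | CC(C)(C)[Si](c1ccccc1)(c1ccccc1)OC/C=C(/C)CCC=C(C)C | intermediate
3 | (2E,6Z)-8-[(tert-butyldiphenylsilyl)oxy]-2,6-dimethylocta-2,6-dien-1-ol | CC(C)(C)[Si](c1ccccc1)(c1ccccc1)OC/C=C(/C)CC/C=C(\C)CO | intermediate (not isolated)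
4 | (2E,6Z)-8-[(tert-butyldiphenylsilyl)oxy]-2,6-dimethylocta-2,6-dienal | CC(C)(C)[Si](c1ccccc1)(c1ccccc1)OC/C=C(/C)CC/C=C(\C)C=O | intermediate
5 | allenylboronic acid pinacol ester, 4,4,5,5-tetramethyl-2-(propa-1,2-dien-1-yl)-1,3,2-dioxaborolane | C=C=CB1OC(C)(C)C(C)(C)O1 | starting material
6 | pinacol borate ester of 7 (O–B(pin) on C8) | CC(C)(C)[Si](c1ccccc1)(c1ccccc1)OC/C=C(/C)CC/C=C(\C)[C@H](CC#C)OB1OC(C)(C)C(C)(C)O1 | intermediate (not isolated)
7 | (4S,5E,9Z)-11-[(tert-butyldiphenylsilyl)oxy]-5,9-dimethylundeca-5,9-dien-1-yn-4-ol (8S in target numbering) | CC(C)(C)[Si](c1ccccc1)(c1ccccc1)OC/C=C(/C)CC/C=C(\C)[C@H](CC#C)O | intermediate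
8 | triethylsilyl ether of 7 | CC(C)(C)[Si](c1ccccc1)(c1ccccc1)OC/C=C(/C)CC/C=C(\C)[C@H](CC#C)O[Si](CC)(CC)CC | intermediate
9 | acrolein | C=CC=O | starting material
10 | (3R,7S,8E,12Z)-14-[(tert-butyldiphenylsilyl)oxy]-8,12-dimethyl-7-[(triethylsilyl)oxy]tetradeca-1,8,12-trien-4-yn-3-ol (8S,14R in target numbering) | CC(C)(C)[Si](c1ccccc1)(c1ccccc1)OC/C=C(/C)CC/C=C(\C)[C@H](CC#C[C@H](O)C=C)O[Si](CC)(CC)CC | intermediate
11 | (3R,4E,7S,8E,12Z)-14-[(tert-butyldiphenylsilyl)oxy]-8,12-dimethyl-4-(tributylstannyl)-7-[(triethylsilyl)oxy]tetradeca-1,4,8,12-tetraen-3-ol | CC(C)(C)[Si](c1ccccc1)(c1ccccc1)OC/C=C(/C)CC/C=C(\C)[C@H](C/C=C(/[Sn](CCCC)(CCCC)CCCC)[C@H](O)C=C)O[Si](CC)(CC)CC | intermediate (not isolated)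
12 | (3R,4E,7S,8E,12Z)-14-[(tert-butyldiphenylsilyl)oxy]-4-iodo-8,12-dimethyl-7-[(triethylsilyl)oxy]tetradeca-1,4,8,12-tetraen-3-ol | CC(C)(C)[Si](c1ccccc1)(c1ccccc1)OC/C=C(/C)CC/C=C(\C)[C@H](C/C=C(/I)[C@H](O)C=C)O[Si](CC)(CC)CC | intermediate
13 | tert-butyldimethylsilyl ether of 12 (C14 OTBS) | CC(C)(C)[Si](c1ccccc1)(c1ccccc1)OC/C=C(/C)CC/C=C(\C)[C@H](C/C=C(/I)[C@H](O[Si](C)(C)C(C)(C)C)C=C)O[Si](CC)(CC)CC | intermediate
14 | (2E,5S,6E,10Z)-2-[(1R)-1-[(tert-butyldimethylsilyl)oxy]prop-2-en-1-yl]-12-[(tert-butyldiphenylsilyl)oxy]-6,10-dimethyl-5-[(triethylsilyl)oxy]dodeca-2,6,10-trienoic acid | CC(C)(C)[Si](c1ccccc1)(c1ccccc1)OC/C=C(/C)CC/C=C(\C)[C@H](C/C=C(/C(=O)O)[C@H](O[Si](C)(C)C(C)(C)C)C=C)O[Si](CC)(CC)CC | intermediate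
15 | 2-methylbut-3-en-2-ol | C=CC(C)(C)O | starting material
16 | acid chloride of 14 | CC(C)(C)[Si](c1ccccc1)(c1ccccc1)OC/C=C(/C)CC/C=C(\C)[C@H](C/C=C(/C(Cl)=O)[C@H](O[Si](C)(C)C(C)(C)C)C=C)O[Si](CC)(CC)CC | intermediate (not isolated)
17 | 2-methylbut-3-en-2-yl ester of 14 | CC(C)(C)[Si](c1ccccc1)(c1ccccc1)OC/C=C(/C)CC/C=C(\C)[C@H](C/C=C(/C(=O)OC(C)(C)C=C)[C@H](O[Si](C)(C)C(C)(C)C)C=C)O[Si](CC)(CC)CC | intermediate
18 | (3E,4R)-4-[(tert-butyldimethylsilyl)oxy]-3-[(3S,4E,8Z)-10-[(tert-butyldiphenylsilyl)oxy]-4,8-dimethyl-3-[(triethylsilyl)oxy]deca-4,8-dien-1-ylidene]-7,7-dimethyl-4,7-dihydrooxepin-2(3H)-one | CC(C)(C)[Si](c1ccccc1)(c1ccccc1)OC/C=C(/C)CC/C=C(\C)[C@H](C/C=C1/C(=O)OC(C)(C)C=C[C@H]1O[Si](C)(C)C(C)(C)C)O[Si](CC)(CC)CC | intermediate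
19 | (3E,4S,5R)-4-[(tert-butyldimethylsilyl)oxy]-3-[(3S,4E,8Z)-10-[(tert-butyldiphenylsilyl)oxy]-4,8-dimethyl-3-[(triethylsilyl)oxy]deca-4,8-dien-1-ylidene]-5-(2-methylprop-1-en-1-yl)dihydrofuran-2(3H)-one | CC(C)(C)[Si](c1ccccc1)(c1ccccc1)OC/C=C(/C)CC/C=C(\C)[C@H](C/C=C1/C(=O)O[C@H](C=C(C)C)[C@H]1O[Si](C)(C)C(C)(C)C)O[Si](CC)(CC)CC | intermediate
20 | C8 alcohol from 19 (C1 OTBDPS, C8 OH, C14 OTBS) | CC(C)(C)[Si](c1ccccc1)(c1ccccc1)OC/C=C(/C)CC/C=C(\C)[C@H](C/C=C1/C(=O)O[C@H](C=C(C)C)[C@H]1O[Si](C)(C)C(C)(C)C)O | intermediate
21 | C8 acetate of 20 | CC(C)(C)[Si](c1ccccc1)(c1ccccc1)OC/C=C(/C)CC/C=C(\C)[C@H](C/C=C1/C(=O)O[C@H](C=C(C)C)[C@H]1O[Si](C)(C)C(C)(C)C)OC(C)=O | intermediate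
22 | (3E,4S,5R)-3-[(3S,4E,8Z)-3-acetoxy-10-hydroxy-4,8-dimethyldeca-4,8-dien-1-ylidene]-4-hydroxy-5-(2-methylprop-1-en-1-yl)dihydrofuran-2(3H)-one | OC/C=C(/C)CC/C=C(\C)[C@H](C/C=C1/C(=O)O[C@H](C=C(C)C)[C@H]1O)OC(C)=O | intermediate
23 | (E)-3-methylpent-2-enoic acid | CC/C(C)=C/C(=O)O | starting material
24 | O-acylisourea from 23 and N,N′-diisopropylcarbodiimide | CC/C(C)=C/C(=O)OC(=NC(C)C)NC(C)C | intermediate (not isolated)
25 | CNP0168501.1 (C1 (E)-3-methylpent-2-enoate, 8S acetate, 13R,14S lactone) | CC/C(C)=C/C(=O)OC/C=C(/C)CC/C=C(\C)[C@H](C/C=C1/C(=O)O[C@H](C=C(C)C)[C@H]1O)OC(C)=O | target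

Total step count: 15
Longest linear sequence: 15 steps (from nerol 1; compounds 5, 9, 15 and 23 are bought)

Steps most likely to fail

1. Step 11 (ring contraction). The endocyclic C–O bond may not reach the alignment with the alkene π system that ionisation needs. The allyl intermediate may also lose a β-hydrogen from a C2′ methyl group and collapse to a diene acid, or equilibration may stop before the C13 epimers have converged. The fallback uses known chemistry, an acyclic Tsuji–Trost lactonisation, and sets out from acid 14. Cross-metathesis (second-generation Hoveyda–Grubbs catalyst, CH2Cl2, 40 °C) with an excess of methyl 2-methylbut-3-en-2-yl carbonate F1, made from 15 with n-BuLi and methyl chloroformate, should give the (E)-allylic tertiary carbonate acid F2. Pd(PPh3)4 in THF then ionises the carbonate, carbon dioxide and methanol are lost, and the carboxylate closes on C13 of the same allyl unit to give the trans lactone. The route is rejoined at 19; steps 9 and 10 are then not needed.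

2. Step 10 (ring-closing metathesis). The alkene next to the quaternary carbon may engage too slowly, so that the ruthenium carbene formed at C13 is diverted into ring closure onto the C6=C7 alkene or into oligomerisation. The fallback is a relay ring-closing metathesis and sets out from acid 14. Lithiated allyl propargyl ether and acetone give 5-(allyloxy)-2-methylpent-3-yn-2-ol F3, and Lindlar semihydrogenation (Pd on CaCO3 poisoned with Pb(OAc)2, quinoline, H2) gives (Z)-5-(allyloxy)-2-methylpent-3-en-2-ol F4. Its lithium alkoxide is acylated by acid chloride 16 as in step 9 to give the relay ester F5. The catalyst should load on the unhindered allyl ether terminus, expel 2,5-dihydrofuran and so arrive as a carbene on C1′, from where only the seven-membered closure onto the C14 vinyl group is within reach. The route is rejoined at 18.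

3. Step 5 (alkynylation of acrolein). Enantiofacial discrimination may be poor with this small, polymerisation-prone aldehyde, and methyl transfer from zinc may compete. The fallback is an uncatalysed addition followed by enzymatic kinetic resolution and sets out from alkyne 8. Deprotonation with n-BuLi (THF, −78 °C) and addition to acrolein gives the C14-epimeric alcohol F6. Burkholderia cepacia lipase with vinyl acetate should, by the usual empirical rule for lipases and secondary alcohols, acetylate the 14R epimer to the (14R)-acetate F7, which is separated from the unreacted 14S alcohol. Methanolysis (K2CO3, MeOH, 0 °C) returns the route at 10.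

Further compounds
F1 | step 11 | methyl 2-methylbut-3-en-2-yl carbonate | COC(=O)OC(C)(C)C=C
F2 | step 11 | acid 14 carrying an (E)-CH=CH–C(CH3)2–OCO2CH3 group on C14 in place of vinyl | CC(C)(C)[Si](c1ccccc1)(c1ccccc1)OC/C=C(/C)CC/C=C(\C)[C@H](C/C=C(/C(=O)O)[C@H](O[Si](C)(C)C(C)(C)C)/C=C/C(C)(C)OC(=O)OC)O[Si](CC)(CC)CC
F3 | step 10 | 5-(allyloxy)-2-methylpent-3-yn-2-ol | CC(C)(O)C#CCOCC=C
F4 | step 10 | (Z)-5-(allyloxy)-2-methylpent-3-en-2-ol | CC(C)(O)/C=C\COCC=C
F5 | step 10 | (Z)-5-(allyloxy)-2-methylpent-3-en-2-yl ester of 14 (relay ester) | CC(C)(C)[Si](c1ccccc1)(c1ccccc1)OC/C=C(/C)CC/C=C(\C)[C@H](C/C=C(/C(=O)OC(C)(C)/C=C\COCC=C)[C@H](O[Si](C)(C)C(C)(C)C)C=C)O[Si](CC)(CC)CC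
F6 | step 5 | C14-epimeric mixture of enynol 10 | CC(C)(C)[Si](c1ccccc1)(c1ccccc1)OC/C=C(/C)CC/C=C(\C)[C@H](CC#CC(O)C=C)O[Si](CC)(CC)CC
F7 | step 5 | (14R)-acetate of 10 | CC(C)(C)[Si](c1ccccc1)(c1ccccc1)OC/C=C(/C)CC/C=C(\C)[C@H](CC#C[C@H](OC(C)=O)C=C)O[Si](CC)(CC)CC
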